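The route rests on opening the C3=C4 double bond of the pyranone ring of coumarin unit A (the 7-hydroxy-6-methoxy half). This bond is exploited because it is the one alkene of the target that unravels into two terminal olefins held on an aryl ester, while the C3–O–C7' ether to unit B stays on a plain acrylate carbon. Ring-closing metathesis then creates C3=C4 and closes the lactone ring of unit A in a single operation, with loss of ethene. The precursor is the ester of a MOM-protected 2-vinylphenol with the 2-aryloxyacrylic acid derived from scopoletin; unit B travels intact, its endocyclic C3'=C4' alkene a spectator.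

Key step: step 6

Remark: under the basic conditions used, phenols and acids exist as their conjugate bases and are reprotonated on work-up; such salts, like catalyst-bound species, are regarded as forms of the parent compound.

Step 1
Reactants: 1 scopoletin (7-hydroxy-6-methoxychromen-2-one); 2 methyl 2,3-dibromopropanoate
Product: 4 methyl 2-[(6-methoxy-2-oxochromen-7-yl)oxy]prop-2-enoate, via methyl 3-bromo-2-aryloxypropanoate 3 (not isolated)
Conditions: K2CO3 (3 equiv), 2 (1.3 equiv, added dropwise), acetone, reflux
Reagents that add atoms: none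
Why: Williamson-type SN2 displacement of the carbonyl-activated C2 bromide by the scopoletin phenoxide should give 3, and E1cB loss of HBr then gives 4, a captodative acrylate that cannot eliminate further and is a poor acceptor for a second phenoxide.

Step 2
Reactants: 4 methyl 2-[(6-methoxy-2-oxochromen-7-yl)oxy]prop-2-enoate
Product: 6 2-[(6-methoxy-2-oxochromen-7-yl)oxy]prop-2-enoic acid, via ring-opened trilithium salt 5 (not isolated)
Conditions: LiOH·H2O (3.5 equiv), THF/H2O, 0 °C to rt, dark; then 1 M HCl to pH 1, rt
Reagents that add atoms: lithium hydroxide, [Li+].[OH-]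
Why: Saponification of the methyl ester; hydroxide also opens the lactone of unit B to the (Z)-2-hydroxycinnamate, which should keep its geometry in the cold and dark and reclose spontaneously on acidification, while the 2-oxygenated acrylate is too poor a Michael acceptor to take up hydroxide.

Step 3
Reactants: 7 2,4-dihydroxy-5-methoxybenzaldehyde
Product: 8 2-hydroxy-5-methoxy-4-(methoxymethoxy)benzaldehyde
Conditions: MOMCl (1.1 equiv), K2CO3 (1.2 equiv), acetone, 0 °C to rt
Reagents that add atoms: chloromethyl methyl ether (MOMCl), COCCl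
Why: Regioselective Williamson etherification: the C4 hydroxyl, para to the formyl group, is the more acidic and accessible one, whereas the C2 hydroxyl is held in an intramolecular hydrogen bond to the aldehyde.

Step 4
Reactants: 8 2-hydroxy-5-methoxy-4-(methoxymethoxy)benzaldehyde; 9 methyltriphenylphosphonium bromide
Product: 11 2-ethenyl-4-methoxy-5-(methoxymethoxy)phenol, via methylenetriphenylphosphorane 10 (not isolated)
Conditions: 9 (2.6 equiv), KOtBu (2.5 equiv), THF, 0 °C; then 8, 0 °C to rt; aq NH4Cl quench; product kept cold over BHT and used promptly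
Reagents that add atoms: none
Why: Wittig methylenation with the non-stabilised ylide 10, taken in excess because the first equivalent only deprotonates the phenol; the MOM acetal is inert to base.

Step 5
Reactants: 6 2-[(6-methoxy-2-oxochromen-7-yl)oxy]prop-2-enoic acid; 11 2-ethenyl-4-methoxy-5-(methoxymethoxy)phenol
Product: 13 2-ethenyl-4-methoxy-5-(methoxymethoxy)phenyl 2-[(6-methoxy-2-oxochromen-7-yl)oxy]prop-2-enoate, via O-acylisourea 12 (not isolated)
Conditions: DCC (1.2 equiv), DMAP (0.1 equiv), CH2Cl2, 0 °C to rt
Reagents that add atoms: none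
Why: Steglich esterification: DCC activates acid 6 as O-acylisourea 12 and DMAP relays the acyl group to the phenol under neutral conditions that should leave the styrene, the MOM acetal, the enol ether and the lactone untouched.

Step 6
Reactants: 13 2-ethenyl-4-methoxy-5-(methoxymethoxy)phenyl 2-[(6-methoxy-2-oxochromen-7-yl)oxy]prop-2-enoate
Product: 14 6-methoxy-7-(methoxymethoxy)-3-[(6-methoxy-2-oxochromen-7-yl)oxy]chromen-2-one
Conditions: RuCl2(H2IMes)(=CH-C6H4-2-OiPr), the second-generation Hoveyda–Grubbs catalyst (H2IMes = 1,3-dimesitylimidazolidin-2-ylidene; 10 mol % in two portions), toluene, 0.005 M, 80 °C, Ar sparge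
Reagents that add atoms: none
Why: Ring-closing olefin metathesis by the metallacyclobutane mechanism: the ruthenium alkylidene exchanges onto the monosubstituted styrene of 13 to give an aryl-substituted benzylidene, which adds [2+2] to the tethered 1,1-disubstituted acrylate alkene and cycloreverts to the C3=C4 bond and Ru=CH2, ethene being swept out. The closest known reaction type is the metathesis closure of 2-vinylphenyl acrylates and methacrylates to coumarins, together with closures onto 2-alkoxyacrylates. The one ring formed is the six-membered pyranone of unit A, closed by joining the two alkene termini across the preformed aryl ester, so the new alkene is necessarily cis within the ring and no stereocentre arises. Chemoselectivity among three alkenes is needed: initiation should occur only at the unhindered styrene, the captodative acrylate is too hindered to load or dimerise and is reached only intramolecularly, and the endocyclic conjugated C3'=C4' alkene of unit B is inert. The metallacycle places ruthenium on the CH2 terminus, so no deactivated oxygen-substituted carbene is formed, and heating in dilute toluene populates the s-cis ester rotamer and suppresses stilbene-type dimerisation.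

Step 7
Reactants: 14 6-methoxy-7-(methoxymethoxy)-3-[(6-methoxy-2-oxochromen-7-yl)oxy]chromen-2-one
Product: 15 7-hydroxy-6-methoxy-3-[(6-methoxy-2-oxochromen-7-yl)oxy]chromen-2-one (target)
Conditions: HCl (2 M in MeOH), THF, 45 °C
Reagents that add atoms: none
Why: Acid-catalysed solvolysis of the aryl MOM acetal, which passes the methoxymethyl group to methanol; both coumarin lactones and the C3–O–C7' vinyl aryl ether, deactivated by the lactone carbonyl, should be stable to dilute acid.

Compound list
1 | scopoletin (7-hydroxy-6-methoxychromen-2-one) | COc1cc2ccc(=O)oc2cc1O | starting material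
2 | methyl 2,3-dibromopropanoate (racemic) | COC(=O)C(Br)CBr | starting material
3 | methyl 3-bromo-2-[(6-methoxy-2-oxochromen-7-yl)oxy]propanoate (racemic) | COC(=O)C(CBr)Oc1cc2oc(=O)ccc2cc1OC | intermediate
4 | methyl 2-[(6-methoxy-2-oxochromen-7-yl)oxy]prop-2-enoate | COC(=O)C(=C)Oc1cc2oc(=O)ccc2cc1OC | intermediate
5 | trilithium (2Z)-3-{4-[(1-carboxylatoethenyl)oxy]-5-methoxy-2-oxidophenyl}prop-2-enoate | [Li+].[Li+].[Li+].[O-]C(=O)C(=C)Oc1cc([O-])c(/C=C\C([O-])=O)cc1OC | intermediate
6 | 2-[(6-methoxy-2-oxochromen-7-yl)oxy]prop-2-enoic acid | OC(=O)C(=C)Oc1cc2oc(=O)ccc2cc1OC | intermediate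
7 | 2,4-dihydroxy-5-methoxybenzaldehyde | COc1cc(C=O)c(O)cc1O | starting material
8 | 2-hydroxy-5-methoxy-4-(methoxymethoxy)benzaldehyde | COCOc1cc(O)c(C=O)cc1OC | intermediate
9 | methyltriphenylphosphonium bromide | [Br-].C[P+](c1ccccc1)(c1ccccc1)c1ccccc1 | starting material
10 | methylenetriphenylphosphorane | C=P(c1ccccc1)(c1ccccc1)c1ccccc1 | intermediate
11 | 2-ethenyl-4-methoxy-5-(methoxymethoxy)phenol | C=Cc1cc(OC)c(OCOC)cc1O | intermediate
12 | N,N'-dicyclohexyl-O-{2-[(6-methoxy-2-oxochromen-7-yl)oxy]prop-2-enoyl}isourea | C=C(Oc1cc2oc(=O)ccc2cc1OC)C(=O)OC(=NC1CCCCC1)NC1CCCCC1 | intermediate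
13 | 2-ethenyl-4-methoxy-5-(methoxymethoxy)phenyl 2-[(6-methoxy-2-oxochromen-7-yl)oxy]prop-2-enoate | C=Cc1cc(OC)c(OCOC)cc1OC(=O)C(=C)Oc1cc2oc(=O)ccc2cc1OC | intermediate
14 | 6-methoxy-7-(methoxymethoxy)-3-[(6-methoxy-2-oxochromen-7-yl)oxy]chromen-2-one | COCOc1cc2oc(=O)c(Oc3cc4oc(=O)ccc4cc3OC)cc2cc1OC | intermediate
15 | 7-hydroxy-6-methoxy-3-[(6-methoxy-2-oxochromen-7-yl)oxy]chromen-2-one | COc1cc2cc(Oc3cc4oc(=O)ccc4cc3OC)c(=O)oc2cc1O | target

Total step count: 7. Longest linear sequence: 5 steps (steps 1, 2, 5, 6, 7 from scopoletin, or steps 3, 4, 5, 6, 7 from the aldehyde).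

Steps most likely to fail

Step 6. The benzylidene formed at the styrene may fail to reach the hindered, electron-poor 1,1-disubstituted alkene while the ester rests in its s-trans rotamer, so that catalyst decay and intermolecular dimerisation of the styrene take over. The fallback makes the same C3=C4 bond by carbonyl condensation; it sets out from 1 and 8 and returns at 14. Scopoletin 1 is O-alkylated with tert-butyl bromoacetate (K2CO3, acetone, reflux) to tert-butyl 2-[(6-methoxy-2-oxochromen-7-yl)oxy]acetate F1, which TFA in CH2Cl2 should convert into 2-[(6-methoxy-2-oxochromen-7-yl)oxy]acetic acid F2. DCC/DMAP coupling of F2, through N,N'-dicyclohexyl-O-{2-[(6-methoxy-2-oxochromen-7-yl)oxy]acetyl}isourea F3 (not isolated), with the free phenol of aldehyde 8 gives 2-formyl-4-methoxy-5-(methoxymethoxy)phenyl 2-[(6-methoxy-2-oxochromen-7-yl)oxy]acetate F4. DBU in MeCN at 60 °C then closes the ring by intramolecular Knoevenagel (Perkin-type) condensation of the aryloxyacetate enolate onto the ortho aldehyde, with loss of water, to give 14.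

Step 1. Dehydrobromination of 2 to the 2-bromoacrylate may outrun substitution; the phenoxide would then add at C3, and the sequence could stall at the bromo adduct or end with the oxygen on the wrong carbon. The fallback fixes the oxygen at C2 by construction; it sets out from 1 and returns at 4. Diazo transfer onto trimethyl phosphonoacetate (4-acetamidobenzenesulfonyl azide, DBU, MeCN) gives methyl 2-diazo-2-(dimethoxyphosphoryl)acetate F5. O–H insertion of its carbenoid into scopoletin 1, catalysed by Rh2(OAc)4 (dirhodium tetraacetate) in toluene at 80 °C, should give methyl 2-(dimethoxyphosphoryl)-2-[(6-methoxy-2-oxochromen-7-yl)oxy]acetate F6. Horner–Wadsworth–Emmons olefination of F6 with aqueous formaldehyde (K2CO3, THF/H2O, rt) delivers 4.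

Step 2. Hydroxide opens the lactone of unit B, and the ring-opened cinnamate may isomerise from Z to E so that it no longer recloses, or hydroxide may add to the acrylate. The fallback avoids base by using an acid-labile ester; it sets out from 1 and returns at 6. The etherification of step 1 is run with tert-butyl 2,3-dibromopropanoate (K2CO3, acetone, reflux), passing through tert-butyl 3-bromo-2-[(6-methoxy-2-oxochromen-7-yl)oxy]propanoate F7 (not isolated), to give tert-butyl 2-[(6-methoxy-2-oxochromen-7-yl)oxy]prop-2-enoate F8. Acidolysis of F8 with TFA in CH2Cl2 at rt should release acid 6 with loss of isobutene, the lactone never meeting hydroxide.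

Further compounds
F1 | step 6 | tert-butyl 2-[(6-methoxy-2-oxochromen-7-yl)oxy]acetate | CC(C)(C)OC(=O)COc1cc2oc(=O)ccc2cc1OC
F2 | step 6 | 2-[(6-methoxy-2-oxochromen-7-yl)oxy]acetic acid | OC(=O)COc1cc2oc(=O)ccc2cc1OC
F3 | step 6 | N,N'-dicyclohexyl-O-{2-[(6-methoxy-2-oxochromen-7-yl)oxy]acetyl}isourea | O=C(COc1cc2oc(=O)ccc2cc1OC)OC(=NC1CCCCC1)NC1CCCCC1
F4 | step 6 | 2-formyl-4-methoxy-5-(methoxymethoxy)phenyl 2-[(6-methoxy-2-oxochromen-7-yl)oxy]acetate | COCOc1cc(OC(=O)COc2cc3oc(=O)ccc3cc2OC)c(C=O)cc1OC
F5 | step 1 | methyl 2-diazo-2-(dimethoxyphosphoryl)acetate | COC(=O)C(=[N+]=[N-])P(=O)(OC)OC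
F6 | step 1 | methyl 2-(dimethoxyphosphoryl)-2-[(6-methoxy-2-oxochromen-7-yl)oxy]acetate (racemic) | COC(=O)C(Oc1cc2oc(=O)ccc2cc1OC)P(=O)(OC)OC
F7 | step 2 | tert-butyl 3-bromo-2-[(6-methoxy-2-oxochromen-7-yl)oxy]propanoate (racemic) | CC(C)(C)OC(=O)C(CBr)Oc1cc2oc(=O)ccc2cc1OC
F8 | step 2 | tert-butyl 2-[(6-methoxy-2-oxochromen-7-yl)oxy]prop-2-enoate | CC(C)(C)OC(=O)C(=C)Oc1cc2oc(=O)ccc2cc1OC
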